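All runs stem from a simulated flask on assumed constants.

- A small charge of G, 5.0 mM, was what I planned this flask around. Tuesday's run at cL 0.34 M read 13.9 % of Q at 5.00 min and Wednesday's at cL 0.75 M read 14.6 % at 4.00 min, while Monday's, with cG 10 mM, read twice Tuesday's level, 26.0 % at 8.00 min. I therefore read the stop as tied to cG rather than to cL, kept J and X as they were, and set cL at 0.500 M.

the same everywhere: J 0.50 M; X 0.50 M
- Tuesday's: L 0.34 M; G 5 mM; run made earlier
- Wednesday's: L 0.75 M; G 5 mM; run made earlier
- Monday's: L 0.50 M; G 10 mM; run made earlier
- flask: L 0.500 M; G 5.0 mM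

| run | time / min | Q / % |
|---|---|---|
| Tuesday's | 0.667 | 5.0 |
| Tuesday's | 2.00 | 9.3 |
| Tuesday's | 3.00 | 11.2 |
| Tuesday's | 5.00 | 13.9 |
| Tuesday's | 8.00 | 13.5 |
| Wednesday's | 1.33 | 14.1 |
| Wednesday's | 3.00 | 14.6 |
| Wednesday's | 4.00 | 14.6 |
| Wednesday's | 6.00 | 14.1 |
| Wednesday's | 8.00 | 17.1 |
| Monday's | 0.667 | 12.0 |
| Monday's | 2.00 | 18.6 |
| Monday's | 3.00 | 21.2 |
| Monday's | 5.00 | 24.8 |
| Monday's | 8.00 | 26.0 |

(each reading ± 1 percentage point)

- G is single-handed; J and X are mirror images of each other, charged as a racemate, each of them at the stated concentration

* apparent order in G when 5.0 % of the J and X together are converted (percent change of the rate of making Q for one percent more G charged)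

- From Monday's run I took the Q made per G charged, n, the turnover number, as 26.0, and from it I carried the spent share f, the fraction of the charged G lost once a given amount of Q is made, which is that Q divided by n·cG.
- The share of X in the conversion was unread, so I split 5.0 % evenly between J and X, which made f 19.2 %. Taking the rate as following the live G, cG minus Q/n, the order at fixed conversion is one over (one minus f), so I committed to 1.24 and would watch the earliest readings.
- The forecast was 1, on the ground that “The underlying order in G is therefore only about 0.5”, so my figure stood higher than the forecast's.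
- The flask gave 1.2, with 17.9 % of G already Z once 5.0 % of J and X together were converted, against my f of 19.2 %.

    L + G + X → G + E (k = 0.773 L² mol⁻² s⁻¹)
    L + G + J → G + Q (k = 1.81 L² mol⁻² s⁻¹)
    L + G → Z (k = 0.0225 L mol⁻¹ s⁻¹)

- Part of what set the order of this flask comes from Z: this flask without the path L + G → Z gave 1.0 instead of 1.2, because at one cL a fixed conversion costs a fixed amount of G, which is a smaller share of a larger charge. In Monday's run, at cG 10 mM, I reckoned f at 9.60 % for that conversion, which gives an order of 1.11.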